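**Assumption:** the target SMILES has no stereocentre and no stereogenic double bond, so there is one achiral compound to make and no enantiomer to control; the side chain is read as n-nonadecyl (19 carbons).

## Retrosynthetic overview

Listed from the building blocks up; read upward for the retrosynthetic direction.

1. Building blocks, both commercial: 3-methylpentane-2,4-dione (1) and methyl icosanoate (2). Compound 1 supplies five ring carbons, both resorcinol oxygens and the ring methyl; 2 supplies the sixth ring carbon and the nonadecyl chain.
2. Chain disconnection (C5–C6): the 1,3-dianion of 1 (3) plus 2 ⇒ 3-methylpentacosane-2,4,6-trione (4), a methyl-branched, decarboxylated tetraketide.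
3. Ring disconnection (C1–C6, the only ring): aldol closure of 4 with loss of water ⇒ 2-methyl-5-nonadecylresorcinol (5), the alkylresorcinol folding of a fatty-acyl-primed polyketide chain, run in the same flask as line 2.
4. C–O disconnection: para-oxygenation of 5 ⇒ capiquinone C (6).
5. Order: chain assembly → carbocycle (aldol/aromatisation) → quinone oxidation. One ring, no stereocentre.

## Route

**Step 1**
Reactants: 1 3-methylpentane-2,4-dione (2.2 equiv); 2 methyl icosanoate (1.0 equiv)
Product: 5 2-methyl-5-nonadecylbenzene-1,3-diol, via dilithium dianion 3 (not isolated), via open-chain triketone 4 (not isolated)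
Conditions: LiN(iPr)2 (4.4 equiv), THF, 0 °C; then 2, 0 °C → rt; then 2 M aq KOH, MeOH, 55 °C, Ar; HCl to pH 3 at 0 °C
Reagents that add atoms: none
Why: A β-diketone 1,3-dianion is acylated at its terminal carbon by an ester (Hauser–Harris Claisen-type C-acylation, the second equivalent of 3 taking the proton of the more acidic product), and the resulting 2,4,6-triketone closes in aqueous alkali by intramolecular aldol addition of its CH3 terminus (C1) to the C6 carbonyl followed by dehydration and enolisation (Collie-type polyketone aromatisation, the flask counterpart of alkylresorcinol folding), closure from the CH3 end being expected because the nucleophile is primary and the C3 methyl pushes C1 and C5 together, whereas closure of the chain CH2 onto C2 would need a secondary carbanion to attack an α-branched carbonyl; no stereocentre is formed.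

**Step 2**
Reactants: 5 2-methyl-5-nonadecylbenzene-1,3-diol
Product: 6 capiquinone C (3-hydroxy-2-methyl-5-nonadecylcyclohexa-2,5-diene-1,4-dione, also written 2-hydroxy-3-methyl-6-nonadecyl-1,4-benzoquinone)
Conditions: (KO3S)2NO (2.5 equiv), aq KH2PO4 (pH 6), methyltrioctylammonium chloride (10 mol %), CH2Cl2/H2O, rt; dilute HCl work-up
Reagents that add atoms: potassium nitrosodisulfonate (Fremy's salt), [K+].[K+].[O]N(S(=O)(=O)[O-])S(=O)(=O)[O-]
Why: Teuber oxidation, in which (KO3S)2NO abstracts the phenolic hydrogen and a second equivalent couples at the free carbon para to that oxygen (C4 and C6 are equivalent by symmetry and C2 is blocked by methyl, so only one hydroxyquinone can form), and loss of imidodisulfonate then gives the para-quinone with the second hydroxyl left in place; no stereocentre is formed.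

## Compound list

1 | 3-methylpentane-2,4-dione | CC(=O)C(C)C(C)=O | starting material
2 | methyl icosanoate (methyl arachidate) | CCCCCCCCCCCCCCCCCCCC(=O)OC | starting material
3 | dilithium 3-methylpenta-1,3-diene-2,4-diolate (1,3-dianion of 1; delocalised, no defined geometry) | [Li+].[Li+].C=C([O-])C(C)=C(C)[O-] | intermediate (not isolated)
4 | 3-methylpentacosane-2,4,6-trione (present as its enolate salts, drawn as the neutral triketo form; C3 is racemic and enolised) | CCCCCCCCCCCCCCCCCCCC(=O)CC(=O)C(C)C(C)=O | intermediate (not isolated)
5 | 2-methyl-5-nonadecylbenzene-1,3-diol (achiral) | CCCCCCCCCCCCCCCCCCCC1=CC(O)=C(C)C(O)=C1 | intermediate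
6 | capiquinone C (achiral) | CCCCCCCCCCCCCCCCCCCC1=CC(=O)C(C)=C(O)C1=O | target

## Step count and risks

Total step count: 2. Longest linear sequence: 2 steps.

The route has only two steps, so the three most likely failures are the two stages of step 1 and step 2.

**Step 1, ring-closing stage (highest risk).** The aldol could close the other way, with the chain CH2 attacking C2 to give an isomeric resorcinol, or hot alkali could cleave the triketone by retro-Claisen reaction. The fallback sets out from 4 and comes back at 5. Step 1 is stopped after the acylation by a cold aqueous NH4Cl quench and 4 is isolated. The nucleophile is then placed at a carboxyl-activated carbon, as in the polyketide chain itself. Compound 4 is converted to its trianion (LiN(iPr)2, 3.3 equiv, THF, 0 °C; the third deprotonation takes the CH3 terminus) and carboxylated with CO2 at −78 °C to give 4-methyl-3,5,7-trioxohexacosanoic acid F1. In aqueous acetate buffer at pH 5–6 and rt, the doubly activated C2 of this acid adds to the C7 carbonyl and the adduct dehydrates to 2,4-dihydroxy-3-methyl-6-nonadecylbenzoic acid F2. Heating in DMF at 120 °C decarboxylates it to 5.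

**Step 1, acylation stage.** Dianion 3 may deprotonate the enolisable ester 2 instead of adding to it, returning starting materials. The fallback sets out from 2 (with dianion 3 made as before) and comes back at 4. Ester 2 is reduced with i-Bu2AlH (CH2Cl2, −78 °C) to icosanal F3. Aldol addition of dianion 3 to this aldehyde (THF, −78 °C), which outruns proton transfer, gives 6-hydroxy-3-methylpentacosane-2,4-dione F4 as a mixture of stereoisomers that are all erased later. Oxidation with 2-iodoxybenzoic acid (EtOAc, 75 °C) gives 4, which is closed to 5 with aqueous KOH as in the last stage of step 1.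

**Step 2.** The oxidation may stall in the two-phase system, or the electron-rich hydroxyquinone may be over-oxidised or dimerise. The fallback sets out from 5 and comes back at 6; it brings in the third oxygen through a carbon substituent. Vilsmeier–Haack formylation (POCl3, DMF, MeCN, 0 °C → rt, then H2O) at the only free activated position gives 2,4-dihydroxy-3-methyl-6-nonadecylbenzaldehyde F5. Dakin oxidation (H2O2, NaOH, aq THF, 0 °C) gives 3-methyl-6-nonadecylbenzene-1,2,4-triol F6. This triol is oxidised to 6 with FeCl3 in aqueous ethanol, or simply by air.

## Further compounds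

F1 | step 1 | 4-methyl-3,5,7-trioxohexacosanoic acid | CCCCCCCCCCCCCCCCCCCC(=O)CC(=O)C(C)C(=O)CC(=O)O
F2 | step 1 | 2,4-dihydroxy-3-methyl-6-nonadecylbenzoic acid | CCCCCCCCCCCCCCCCCCCC1=CC(O)=C(C)C(O)=C1C(=O)O
F3 | step 1 | icosanal | CCCCCCCCCCCCCCCCCCCC=O
F4 | step 1 | 6-hydroxy-3-methylpentacosane-2,4-dione (mixture of stereoisomers) | CCCCCCCCCCCCCCCCCCCC(O)CC(=O)C(C)C(C)=O
F5 | step 2 | 2,4-dihydroxy-3-methyl-6-nonadecylbenzaldehyde | CCCCCCCCCCCCCCCCCCCC1=CC(O)=C(C)C(O)=C1C=O
F6 | step 2 | 3-methyl-6-nonadecylbenzene-1,2,4-triol | CCCCCCCCCCCCCCCCCCCC1=CC(O)=C(C)C(O)=C1O
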